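**Retrosynthetic overview**

- Ring C of pervilleanone is opened at O1–C2 and C4–C4a. Both bonds are made in one operation by isomerising an aryl 2-arylacrylate: O→C acyl shift, oxa-Michael closure, then catalyst-controlled protonation at C3.
- The feature that allows this is the ortho-acylphenol / β-aryloxy ketone array of ring C. O1 sits on C8a next to C4a, C4a carries the C4 carbonyl, C2 is β to that carbonyl, and the C7 oxygen is para to C4a. An ester on O1 with iodine on C4a maps onto this array, and the only stereocentre, C3, is a protonation site.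
- Ring B fragment: 2'-hydroxy-3',4'-dimethoxyacetophenone → C5' bromination → γ-selective (reverse) prenyl cross-coupling → acetyl group to acrylic acid by enol triflate carbonylation. Ring A fragment: resorcinol → 4-iodoresorcinol → mono-TIPS ether.
- Rings A and B are bought as arenes. Ring C is the only ring formed, in step 9. Buffered fluoride then removes both silyl ethers.

Key step: step 9

Remark: the facial sense of the catalysed protonation in step 9 cannot be predicted with certainty. The quinine- and quinidine-derived squaramides are pseudo-enantiomers, and the one that gives the 3R product is used.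

**Step 1**
Reactants: 1 2'-hydroxy-3',4'-dimethoxyacetophenone
Product: 2 1-(5-bromo-2-hydroxy-3,4-dimethoxyphenyl)ethan-1-one
Conditions: NBS (1.05 equiv), MeCN, 0 °C to rt
Reagents that add atoms: N-bromosuccinimide, O=C1CCC(=O)N1Br
Why: Electrophilic aromatic bromination takes place at C5, the only free position para to the phenol and ortho to a methoxy group, whereas C6 lies next to the deactivating acetyl group.

**Step 2**
Reactants: 2 1-(5-bromo-2-hydroxy-3,4-dimethoxyphenyl)ethan-1-one
Product: 3 1-[5-bromo-3,4-dimethoxy-2-(triisopropylsilyloxy)phenyl]ethan-1-one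
Conditions: TIPSOTf, 2,6-lutidine, CH2Cl2, 0 °C
Reagents that add atoms: triisopropylsilyl trifluoromethanesulfonate, CC(C)[Si](OS(=O)(=O)C(F)(F)F)(C(C)C)C(C)C
Why: Silyl ether formation with the reactive silyl triflate overcomes the chelation and the two ortho substituents of this phenol, and the TIPS ether then withstands the aqueous base, amide base and organolithium of the later steps.

**Step 3**
Reactants: 3 1-[5-bromo-3,4-dimethoxy-2-(triisopropylsilyloxy)phenyl]ethan-1-one
Product: 4 1-[3,4-dimethoxy-5-(2-methylbut-3-en-2-yl)-2-(triisopropylsilyloxy)phenyl]ethan-1-one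
Conditions: prenylboronic acid pinacol ester, Pd(OAc)2 (cat.), SPhos (cat.), K3PO4, MeCN–H2O, 70 °C
Reagents that add atoms: 4,4,5,5-tetramethyl-2-(3-methylbut-2-en-1-yl)-1,3,2-dioxaborolane, CC(C)=CCB1OC(C)(C)C(C)(C)O1
Why: Suzuki–Miyaura coupling of an allylboronate in its γ-selective mode: SE2' transmetalation puts palladium on the tertiary carbon and reductive elimination from the dicyclohexylbiarylphosphine complex precedes allyl isomerisation, which gives the 1,1-dimethylallyl group and not the linear prenyl group.

**Step 4**
Reactants: 4 1-[3,4-dimethoxy-5-(2-methylbut-3-en-2-yl)-2-(triisopropylsilyloxy)phenyl]ethan-1-one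
Product: 5 1-[3,4-dimethoxy-5-(2-methylbut-3-en-2-yl)-2-(triisopropylsilyloxy)phenyl]ethenyl trifluoromethanesulfonate
Conditions: KN(SiMe3)2, THF, –78 °C; then N-(5-chloropyridin-2-yl)bis(trifluoromethanesulfonimide), –78 °C
Reagents that add atoms: N-(5-chloropyridin-2-yl)bis(trifluoromethanesulfonimide), FC(F)(F)S(=O)(=O)N(c1ccc(Cl)cn1)S(=O)(=O)C(F)(F)F
Why: Enol triflate formation: the methyl ketone is the only enolisable site, and its potassium enolate is trapped on oxygen at –78 °C, where a shift of the bulky silyl group from the phenol oxygen to the enolate oxygen should be slow.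

**Step 5**
Reactants: 5 1-[3,4-dimethoxy-5-(2-methylbut-3-en-2-yl)-2-(triisopropylsilyloxy)phenyl]ethenyl trifluoromethanesulfonate
Product: 6 2-[3,4-dimethoxy-5-(2-methylbut-3-en-2-yl)-2-(triisopropylsilyloxy)phenyl]prop-2-enoic acid
Conditions: Pd(OAc)2 (cat.), PPh3 (cat.), KOAc, CO (1 atm), DMF–H2O, rt
Reagents that add atoms: carbon monoxide, [C-]#[O+]; water, O
Why: Hydroxycarbonylation of an enol triflate (oxidative addition to zerovalent palladium, CO insertion, capture of the acylpalladium by acetate and water) delivers the 2-arylacrylic acid directly, so that no ester has to be saponified next to the aryl silyl ether.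

**Step 6**
Reactants: 7 resorcinol
Product: 8 4-iodoresorcinol (4-iodobenzene-1,3-diol)
Conditions: ICl (1.0 equiv), Et2O, rt
Reagents that add atoms: iodine monochloride, ClI
Why: Electrophilic aromatic iodination of resorcinol with ICl is directed to C4, para to one hydroxyl and ortho to the other, in preference to the crowded C2.

**Step 7**
Reactants: 8 4-iodoresorcinol
Product: 9 2-iodo-5-(triisopropylsilyloxy)phenol
Conditions: TIPSCl (1.0 equiv), imidazole, CH2Cl2–DMF, 0 °C
Reagents that add atoms: chlorotriisopropylsilane, CC(C)[Si](Cl)(C(C)C)C(C)C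
Why: Sterically controlled mono-silylation: the bulky silyl chloride should react at the unhindered hydroxyl para to iodine much faster than at the hydroxyl flanked by iodine, which thus stays free as the future O1.

**Step 8**
Reactants: 6 2-[3,4-dimethoxy-5-(2-methylbut-3-en-2-yl)-2-(triisopropylsilyloxy)phenyl]prop-2-enoic acid; 9 2-iodo-5-(triisopropylsilyloxy)phenol
Product: 10 2-iodo-5-(triisopropylsilyloxy)phenyl 2-[3,4-dimethoxy-5-(2-methylbut-3-en-2-yl)-2-(triisopropylsilyloxy)phenyl]prop-2-enoate
Conditions: EDC·HCl, DMAP, CH2Cl2, 0 °C to rt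
Reagents that add atoms: none
Why: Steglich esterification (carbodiimide activation with DMAP as acyl-transfer catalyst) joins the two fragments through the phenol oxygen ortho to iodine, which sets up the 1,3-relationship between O1 and the acyl carbon needed for the acyl shift.

**Step 9**
Reactants: 10 2-iodo-5-(triisopropylsilyloxy)phenyl 2-[3,4-dimethoxy-5-(2-methylbut-3-en-2-yl)-2-(triisopropylsilyloxy)phenyl]prop-2-enoate
Product: 14 (3R)-3-[3,4-dimethoxy-5-(2-methylbut-3-en-2-yl)-2-(triisopropylsilyloxy)phenyl]-7-(triisopropylsilyloxy)chroman-4-one, via ortho-lithiated ester 11 (not isolated), via lithium acylphenoxide 12 (not isolated), via hydroxy enone 13 (not isolated)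
Conditions: n-BuLi (1.05 equiv), THF–Et2O, –100 °C; MsOH (1.0 equiv), –100 °C; then 3-[3,5-bis(trifluoromethyl)anilino]-4-[(9-deoxy-epi-quinin-9-yl)amino]cyclobut-3-ene-1,2-dione or its epi-quinidine analogue (10 mol % of whichever delivers the 3R ketone), toluene, –40 °C
Reagents that add atoms: none
Why: Proposed new method: iodine–lithium exchange gives aryllithium 11, whose carbanionic carbon (the future C4a) adds to the neighbouring ester carbonyl through a four-membered transition state and opens to the chelated lithium phenoxide 12 (anionic Fries rearrangement, 1,3 O→C acyl shift, forming C4–C4a); neutralisation with one equivalent of MsOH releases hydroxy enone 13, and the bifunctional amine–squaramide then deprotonates the phenol, closes ring C by 6-endo-trig oxa-Michael addition of O1 to the terminal methylene carbon (forming O1–C2) and protonates the resulting chromen-4-olate at C3. The closest known reaction types are the halogen–lithium-exchange-triggered anionic Fries rearrangement of ortho-haloaryl esters, iodine–lithium exchange performed in the presence of conjugated esters, the base-mediated closure of 2-hydroxyaryl 1-arylvinyl ketones to isoflavanones and the cinchona squaramide or thiourea catalysed conjugate addition–enantioselective protonation of α-substituted acrylates and enones; what is new is their telescoped use with protonation as the only stereo-determining event. C3, the only stereocentre, is set under catalyst control: the enolate oxygen is held by the two squaramide N–H bonds and the proton is passed from the quinuclidinium N–H to one face of C3 inside this ion pair, the bulky ortho-silyloxyaryl group on C3 sharpening the facial bias. The step needs exchange to outrun addition of n-BuLi to the acrylate (secured by the aryl iodide, the temperature of –100 °C and the acyl group waiting next to the new carbanion), attack at the carbonyl carbon and not at the alkene (secured by the Z conformation of the aryl ester, which turns the vinyl group away from the lithiated carbon), acylation at C4a only (secured by the iodine, placed para to the silyloxy group) and a catalysed closure that outruns the uncatalysed one (secured by the internal O–H···O=C hydrogen bond of 13, the non-basic lithium mesylate and the low temperature). The weakly basic tertiary amine should not enolise the α-aryl ketone once it is formed, so the configuration at C3 should persist.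

**Step 10**
Reactants: 14 (3R)-3-[3,4-dimethoxy-5-(2-methylbut-3-en-2-yl)-2-(triisopropylsilyloxy)phenyl]-7-(triisopropylsilyloxy)chroman-4-one
Product: 15 pervilleanone, (3R)-7-hydroxy-3-[2-hydroxy-3,4-dimethoxy-5-(2-methylbut-3-en-2-yl)phenyl]chroman-4-one
Conditions: Bu4NF, AcOH (1:1), THF, 0 °C
Reagents that add atoms: none
Why: Fluoride-induced cleavage of both aryl silyl ethers with acetic acid as buffer avoids the strong acid that would ionise the 1,1-dimethylallyl group and the free base that would enolise C3.

**Compound list**

1 | 2'-hydroxy-3',4'-dimethoxyacetophenone | CC(=O)c1ccc(OC)c(OC)c1O | starting material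
2 | 1-(5-bromo-2-hydroxy-3,4-dimethoxyphenyl)ethan-1-one | CC(=O)c1cc(Br)c(OC)c(OC)c1O | intermediate
3 | 1-[5-bromo-3,4-dimethoxy-2-(triisopropylsilyloxy)phenyl]ethan-1-one | CC(=O)c1cc(Br)c(OC)c(OC)c1O[Si](C(C)C)(C(C)C)C(C)C | intermediate
4 | 1-[3,4-dimethoxy-5-(2-methylbut-3-en-2-yl)-2-(triisopropylsilyloxy)phenyl]ethan-1-one | CC(=O)c1cc(C(C)(C)C=C)c(OC)c(OC)c1O[Si](C(C)C)(C(C)C)C(C)C | intermediate
5 | 1-[3,4-dimethoxy-5-(2-methylbut-3-en-2-yl)-2-(triisopropylsilyloxy)phenyl]ethenyl trifluoromethanesulfonate | C=C(OS(=O)(=O)C(F)(F)F)c1cc(C(C)(C)C=C)c(OC)c(OC)c1O[Si](C(C)C)(C(C)C)C(C)C | intermediate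
6 | 2-[3,4-dimethoxy-5-(2-methylbut-3-en-2-yl)-2-(triisopropylsilyloxy)phenyl]prop-2-enoic acid | C=C(C(=O)O)c1cc(C(C)(C)C=C)c(OC)c(OC)c1O[Si](C(C)C)(C(C)C)C(C)C | intermediate
7 | resorcinol | Oc1cccc(O)c1 | starting material
8 | 4-iodoresorcinol | Oc1ccc(I)c(O)c1 | intermediate
9 | 2-iodo-5-(triisopropylsilyloxy)phenol | Oc1cc(O[Si](C(C)C)(C(C)C)C(C)C)ccc1I | intermediate
10 | 2-iodo-5-(triisopropylsilyloxy)phenyl 2-[3,4-dimethoxy-5-(2-methylbut-3-en-2-yl)-2-(triisopropylsilyloxy)phenyl]prop-2-enoate | C=C(C(=O)Oc1cc(O[Si](C(C)C)(C(C)C)C(C)C)ccc1I)c1cc(C(C)(C)C=C)c(OC)c(OC)c1O[Si](C(C)C)(C(C)C)C(C)C | intermediate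
11 | ortho-lithiated ester (lithium in place of iodine in 10) | C=C(C(=O)Oc1cc(O[Si](C(C)C)(C(C)C)C(C)C)ccc1[Li])c1cc(C(C)(C)C=C)c(OC)c(OC)c1O[Si](C(C)C)(C(C)C)C(C)C | intermediate
12 | lithium 2-{2-[3,4-dimethoxy-5-(2-methylbut-3-en-2-yl)-2-(triisopropylsilyloxy)phenyl]prop-2-enoyl}-5-(triisopropylsilyloxy)phenoxide | C=C(C(=O)c1ccc(O[Si](C(C)C)(C(C)C)C(C)C)cc1O[Li])c1cc(C(C)(C)C=C)c(OC)c(OC)c1O[Si](C(C)C)(C(C)C)C(C)C | intermediate
13 | 2-[3,4-dimethoxy-5-(2-methylbut-3-en-2-yl)-2-(triisopropylsilyloxy)phenyl]-1-[2-hydroxy-4-(triisopropylsilyloxy)phenyl]prop-2-en-1-one | C=C(C(=O)c1ccc(O[Si](C(C)C)(C(C)C)C(C)C)cc1O)c1cc(C(C)(C)C=C)c(OC)c(OC)c1O[Si](C(C)C)(C(C)C)C(C)C | intermediate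
14 | (3R)-3-[3,4-dimethoxy-5-(2-methylbut-3-en-2-yl)-2-(triisopropylsilyloxy)phenyl]-7-(triisopropylsilyloxy)chroman-4-one | C=CC(C)(C)c1cc([C@@H]2COc3cc(O[Si](C(C)C)(C(C)C)C(C)C)ccc3C2=O)c(O[Si](C(C)C)(C(C)C)C(C)C)c(OC)c1OC | intermediate
15 | pervilleanone, (3R)-7-hydroxy-3-[2-hydroxy-3,4-dimethoxy-5-(2-methylbut-3-en-2-yl)phenyl]chroman-4-one | C=CC(C)(C)c1cc([C@@H]2COc3cc(O)ccc3C2=O)c(O)c(OC)c1OC | target

**Step count**

Total: 10 steps. Longest linear sequence: 8 steps (steps 1–5, 8, 9 and 10 from compound 1).

**Steps most likely to fail, with fallbacks**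

Step 9 (proposed new method). The protonation may proceed with poor facial discrimination, or the uncatalysed closure may compete with the catalysed one, so that the product is formed with low enantiomeric purity. The fallback sets out from 10 and comes back at 14, and it sets the stereocentre by a reduction–oxidation detour of known type. Ester 10 is treated with n-BuLi at –100 °C as before, but the mixture is quenched with aqueous NH4Cl and stirred with Et3N, so that the hydroxy enone closes to the racemic 3-[3,4-dimethoxy-5-(2-methylbut-3-en-2-yl)-2-(triisopropylsilyloxy)phenyl]-7-(triisopropylsilyloxy)chroman-4-one F1. Asymmetric transfer hydrogenation of F1 with RuCl[(R,R)-TsDPEN](p-cymene) in HCO2H/Et3N runs as a dynamic kinetic resolution, because C3 epimerises through the enol while one enantiomer is reduced faster. By the usual sense of induction for aryl ketones it should give the cis-(3R,4R)-chroman-4-ol F2. Oxidation of F2 with Dess–Martin periodinane and NaHCO3 in CH2Cl2 at 0 °C should return ketone 14 with C3 untouched.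

Step 3. Allyl isomerisation on palladium may outrun reductive elimination at the crowded position next to the methoxy group, which would give the linear prenyl isomer or a stalled coupling. The fallback sets out from 3 and comes back at 4, and it inverts the polarity of the coupling. Bromide 3 is borylated with B2(OH)4, Pd(OAc)2, XPhos and KOAc in EtOH to [5-acetyl-2,3-dimethoxy-4-(triisopropylsilyloxy)phenyl]boronic acid F3. γ-Selective allyl–aryl coupling of F3 with prenyl acetate (Pd(OAc)2, 1,10-phenanthroline, AgSbF6, ClCH2CH2Cl, 60 °C) then gives 4. In this coupling the aryl group is transferred to divalent palladium, the alkene inserts with the aryl group going to the disubstituted carbon, and β-acetoxy elimination releases the 1,1-dimethylallyl arene.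

Step 4. The silyl group may migrate from the phenol oxygen to the enolate oxygen, or the electron-rich 1-arylvinyl triflate may eliminate to the arylalkyne. The fallback sets out from 4 and comes back at 6 (step 5 is bypassed), and it avoids enolate and triflate altogether. Ketone 4 is oxidised with SeO2 in pyridine at 100 °C (Riley oxidation; the 1,1-dimethylallyl group has no allylic hydrogen) to 2-[3,4-dimethoxy-5-(2-methylbut-3-en-2-yl)-2-(triisopropylsilyloxy)phenyl]-2-oxoacetic acid F4. Wittig methylenation of the carboxylate of F4 with excess Ph3P=CH2 (from Ph3PCH3Br and KOt-Bu, THF) gives acrylic acid 6 after acidification.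

**Further compounds**

F1 | step 9 | rac-3-[3,4-dimethoxy-5-(2-methylbut-3-en-2-yl)-2-(triisopropylsilyloxy)phenyl]-7-(triisopropylsilyloxy)chroman-4-one | C=CC(C)(C)c1cc(C2COc3cc(O[Si](C(C)C)(C(C)C)C(C)C)ccc3C2=O)c(O[Si](C(C)C)(C(C)C)C(C)C)c(OC)c1OC
F2 | step 9 | (3R,4R)-3-[3,4-dimethoxy-5-(2-methylbut-3-en-2-yl)-2-(triisopropylsilyloxy)phenyl]-7-(triisopropylsilyloxy)chroman-4-ol | C=CC(C)(C)c1cc([C@@H]2COc3cc(O[Si](C(C)C)(C(C)C)C(C)C)ccc3[C@@H]2O)c(O[Si](C(C)C)(C(C)C)C(C)C)c(OC)c1OC
F3 | step 3 | [5-acetyl-2,3-dimethoxy-4-(triisopropylsilyloxy)phenyl]boronic acid | CC(=O)c1cc(B(O)O)c(OC)c(OC)c1O[Si](C(C)C)(C(C)C)C(C)C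
F4 | step 4 | 2-[3,4-dimethoxy-5-(2-methylbut-3-en-2-yl)-2-(triisopropylsilyloxy)phenyl]-2-oxoacetic acid | O=C(O)C(=O)c1cc(C(C)(C)C=C)c(OC)c(OC)c1O[Si](C(C)C)(C(C)C)C(C)C
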